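## Analysis of the target

The target 31 is a sesquilignan built on a γ-butyrolactone (O1, C2 carbonyl, C3, C4, C5). C4 carries a 4-hydroxy-3-methoxybenzyl group through the benzylic carbon C7. C3 carries a methylene, C7', that is bonded to C5 of a 2-aryl-3-(hydroxymethyl)-2,3-dihydrobenzofuran with a free phenol at its C7. There are four stereocentres in two pairs: lactone C3 and C4 are both S and trans, and dihydrofuran C2 (S) and C3 (R) are trans. The pairs are separated by C7' and the benzo ring, so neither can direct the other and each needs its own source of absolute configuration. The lactone pair is the mirror image of the common (3R,4R) dibenzylbutyrolactone series, which decides the enantiomer of the auxiliary. Sensitive sites are the three phenols (to be kept apart from two methyl ethers), the primary alcohol, the enolisable lactone C3–H, and the dihydrofuran C2–O1 bond, a benzylic ether para to an oxygenated aryl that is open to acid ionisation and hydrogenolysis. The difficulty is to join two stereochemically independent halves as one diastereomer and to finish under mild conditions. The strategy rests on the lactone: C3 and C4 bear trans arylmethyl groups, C7 can be an acyl-anion (dithiane) carbon, C3 is the α-carbon of a lactone enolate, and C5 can be an acetal carbon holding a chiral alkoxy group that is later reduced to the methylene.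

## Retrosynthetic reasoning

**Phenols and primary alcohol.** Target 31 is traced to the tris-benzyl ether 30. Benzyl is chosen because the two methyl ethers must stay and hydrogenolysis is neutral. The primary alcohol of 30 comes from the silyl ether 29.

**C5 methylene.** The C5–H2 of 29 is read as a reduced acetal carbon, leading back to 26, in which C5 carries the menthyloxy group. Forward, basic opening of the acyl acetal releases the auxiliary and an aldehyde (27), hydride gives the hydroxy acid 28, and acid closes the lactone. C3 and C4 are not touched.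

**C7 methylene.** The C7–H2 of 26 is read as a desulfurised dithiane carbon, leading back to 25. This makes C7 a nucleophilic centre.

**C4–C7 and C3–C7' (key disconnection).** Both bonds flank what was the C3=C4 double bond of a butenolide. Cutting them gives three pieces of similar size: dithiane 6, butenolide 4 and benzylic bromide 22. It is cut here and not inside the benzofuran because the benzofuran pair is then carried in intact as a finished electrophile. Both lactone stereocentres arise in one operation under control of C5. Forward, the dithiane anion must add to C4 anti to the C5 alkoxy group and the enolate must be alkylated anti to the new C4 substituent.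

**Butenolide 4.** The acetal C–O bond is cut to give hydroxybutenolide 2 and (+)-menthol 3; 2 comes from furfural 1 by photo-oxygenation. The (3S,4S) lactone requires the (5S) acetal, hence the (+)-enantiomer of the auxiliary.

**Dithiane 6.** Thioacetalisation of O-benzylvanillin 5.

**C7'–Br and C5–C7' of the benzofuran.** Bromide 22 comes from alcohol 21. Its C7' is introduced on the aryl bromide 18 through aryllithium 19 and aldehyde 20. A bromine para to O1 is easy to place by halogenation and survives the ring-forming chemistry.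

**C3 side chain.** Silyl ether 18 comes from alcohol 17, the reduction product of trans ester 16. After reduction C3 is no longer acidic, so the trans relation is fixed.

**C2–C3 of the dihydrofuran.** Cutting this bond in 16 gives diazo ester 14. Forward, a carbenoid inserts into the benzylic C–H of the ortho aryloxymethyl ether: the catalyst sets C2, the first-formed cis ester 15 is epimerised at C3 to trans.

**Aryl–carbon bond.** Diazo ester 14 is cut to aryl iodide 12 and ethyl diazoacetate 13, which supplies both C3 and the future hydroxymethyl carbon. No aldehyde homologation or diazo transfer is needed.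

**Ether and halogens.** Ether 12 comes from phenol 9 and benzylic chloride 11 (from alcohol 10). Phenol 9 comes from 2-(benzyloxy)phenol 7 through 8: the hydroxyl directs bromine para (future C5) and iodine ortho (future C3a). The two halogens are then addressed in turn, iodine first.

## Alternatives that were turned down

**Alternative 1:** The plan would be hung on the C2–C3 bond of the dihydrofuran. Forward, diazo ester A2 loses nitrogen on Rh2(R-PTTL)4, dirhodium tetrakis[N-phthaloyl-(R)-tert-leucinate]. The carbenoid inserts into a benzylic C–H of the neighbouring aryloxymethyl ether, the ring closes, and methoxide turns the cis ester into trans ester A1.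
- For it: the chirality is catalytic, the precursors are achiral, the C–H bond is doubly activated, and the bromine of A1 stays available.
- Against it as the organising step: A1 is only the benzofuran arene. The lactone, two of four stereocentres and both C–C bonds to C3 and C4 are still missing. Enantioselectivity depends on how the catalyst reads an extra ortho benzyloxy group, and the epimerisation runs beside a possible E1cB ring opening.
- Comparison: on catalyst economy and on forming the benzofuran it is at least as good as anything in the chosen plan. For that reason the same insertion is kept as a supporting step (step 9; ethyl ester 16 is the counterpart of A1). The chosen strategy adds what this one lacks: a convergent union that makes two bonds and two stereocentres in one flask under control of a crystalline auxiliary.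

**Alternative 2:** The dihydrofuran ring would be closed last on an arene that already carries the lactone, cutting C3a–C3 and the C–O bond of the hydroxymethyl group. Forward, Bu3SnH turns aryl bromide A4 into an aryl radical at C3a. It attacks the vinyl group 5-exo-trig, and TEMPO captures the primary radical to give alkoxyamine A3.
- For it: ring and oxygen function arrive together, radical conditions spare the enolisable lactone, and C2 relays to C3.
- Against it: A4 needs an enantiopure ether whose carbinol carbon is allylic and benzylic to a para-oxygenated aryl. That centre ionises easily and must be made by substitution on a doubly ortho-substituted phenol. The trans preference of such cyclisations is kinetic and cannot be corrected afterwards. TEMPO also intercepts tin and aryl radicals, and N–O cleavage adds a step. All of this falls at the end of a linear sequence.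
- Comparison: it is stronger in avoiding diazo chemistry. The chosen strategy places its uncertain step in the middle of a convergent route and sets both lactone centres by substrate control that can be checked on a single diastereomer.

**Alternative 3:** C2–C3 and O1–C2 would be cut, again on a lactone-bearing arene. Forward, Cs2CO3 eliminates sulfinate from phenol sulfone A6 to give ortho-quinone methide A7. A chiral benzylic sulfonium ylide adds to its exocyclic carbon and the phenoxide displaces the sulfide, giving A5.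
- For it: two bonds, the ring and both benzofuran stereocentres form in one step; trans selectivity is inherent; no epimerisation is needed. A5 is the same compound as 29 of the chosen route, so the end games coincide.
- Against it: A7 bears a CH2OSi group on its exocyclic carbon and can tautomerise to an ortho-hydroxystyrene (a silyl enol ether) in competition with ylide addition. Enantiocontrol by sulfonium ylides is best established for aryl-substituted quinone methides. A stoichiometric chiral sulfonium salt must be made, and the lactone C3–H sits in carbonate throughout.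
- Comparison: on the benzofuran itself this is the most elegant construction. The chosen strategy offers a central step of a well-established reaction class and stereocontrol that does not depend on a reagent matched to a fragile intermediate.

Key step: step 14

Assumption: the R-configured catalyst Rh2(R-PTTL)4 is taken to induce the (2S) configuration in step 9; if the sense on this substrate is the opposite, the enantiomeric catalyst Rh2(S-PTTL)4 (from L-tert-leucine) is used and nothing else changes.

Remark: alcohol 10 is an article of commerce and is also one borohydride reduction away from 5.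

Abbreviations: Bn = benzyl; TBS = tert-butyldimethylsilyl; Men = (1S,2R,5S)-5-methyl-2-(propan-2-yl)cyclohexyl; ArBn = 4-(benzyloxy)-3-methoxyphenyl; BF = the (2S,3R)-7-(benzyloxy)-2-ArBn-3-(TBSOCH2)-2,3-dihydro-1-benzofuran-5-yl group.

## Route

Step 1
Reactants: 1 furfural
Product: 2 5-hydroxyfuran-2(5H)-one (racemic hemiacetal)
Conditions: O2, rose bengal (cat.), hν (visible), MeOH, rt
Reagents that add atoms: dioxygen, O=O
Why: Dye-sensitised photo-oxygenation of the furan; methanol cleaves the oxygen adduct and carries off the formyl carbon as methyl formate, a standard preparation of this C4 unit.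

Step 2
Reactants: 2 5-hydroxyfuran-2(5H)-one; 3 (+)-menthol
Product: 4 (5S)-5-(MenO)furan-2(5H)-one
Conditions: CSA (cat.), toluene, reflux, Dean–Stark; crystallisation from petroleum ether, mother liquor re-equilibrated (CSA) and recrystallised
Reagents that add atoms: none
Why: Acid-catalysed acetalisation of the pseudo-acid; the C5 epimers interconvert under acid, so crystallisation of the less soluble (5S) diastereomer with recycling of the liquors should give one diastereomer, the mirror image of the known crystalline (−)-menthol acetal.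

Step 3
Reactants: 5 4-(benzyloxy)-3-methoxybenzaldehyde
Product: 6 2-[4-(benzyloxy)-3-methoxyphenyl]-1,3-dithiane
Conditions: HS(CH2)3SH, BF3·OEt2 (cat.), CH2Cl2, 0 °C → rt
Reagents that add atoms: propane-1,3-dithiol, SCCCS
Why: Lewis-acid thioacetalisation of an aromatic aldehyde; the aryl ethers are inert.

Step 4
Reactants: 7 2-(benzyloxy)phenol
Product: 8 2-(benzyloxy)-4-bromophenol
Conditions: NBS (1.0 equiv), MeCN, 0 °C
Reagents that add atoms: N-bromosuccinimide, O=C1CCC(=O)N1Br
Why: Electrophilic aromatic bromination; the free hydroxyl is the strongest director and its para position is open, as in the 4-bromination of guaiacol.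

Step 5
Reactants: 8 2-(benzyloxy)-4-bromophenol
Product: 9 2-(benzyloxy)-4-bromo-6-iodophenol
Conditions: NIS, p-TsOH·H2O (10 mol%), MeCN, rt
Reagents that add atoms: N-iodosuccinimide, O=C1CCC(=O)N1I
Why: Electrophilic iodination at the only free position ortho to the hydroxyl; it places two halogens of different reactivity at the future C3a (I) and C5 (Br).

Step 6
Reactants: 10 [4-(benzyloxy)-3-methoxyphenyl]methanol
Product: 11 1-(benzyloxy)-4-(chloromethyl)-2-methoxybenzene
Conditions: SOCl2, DMF (cat.), CH2Cl2, 0 °C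
Reagents that add atoms: thionyl chloride, O=S(Cl)Cl
Why: Chlorodehydroxylation of a benzylic alcohol through its chlorosulfite; the electron-rich chloride is used without storage.

Step 7
Reactants: 9 2-(benzyloxy)-4-bromo-6-iodophenol; 11 1-(benzyloxy)-4-(chloromethyl)-2-methoxybenzene
Product: 12 1-(benzyloxy)-2-(ArBn-CH2O)-5-bromo-3-iodobenzene
Conditions: K2CO3, KI (cat.), DMF, 50 °C
Reagents that add atoms: none
Why: Williamson ether synthesis; the phenoxide is flanked by two substituents but the benzylic chloride is reactive and iodide catalysis helps.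

Step 8
Reactants: 12 1-(benzyloxy)-2-(ArBn-CH2O)-5-bromo-3-iodobenzene; 13 ethyl diazoacetate
Product: 14 ethyl 2-[3-(benzyloxy)-2-(ArBn-CH2O)-5-bromophenyl]-2-diazoacetate
Conditions: Pd(PPh3)4 (5 mol%), Ag2CO3 (0.5 equiv), Et3N, toluene, rt
Reagents that add atoms: none
Why: Palladium-catalysed arylation of the diazoacetate C–H by an aryl iodide (oxidative addition of zerovalent palladium into C–I, base-assisted palladation of the diazo carbon, reductive elimination with the diazo group kept); at rt the C–I bond reacts and the C–Br bond is left.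

Step 9
Reactants: 14 ethyl 2-[3-(benzyloxy)-2-(ArBn-CH2O)-5-bromophenyl]-2-diazoacetate
Product: 16 ethyl (2S,3S)-7-(benzyloxy)-2-ArBn-5-bromo-2,3-dihydro-1-benzofuran-3-carboxylate (trans ester), via cis ester 15 (not isolated)
Conditions: Rh2(R-PTTL)4 (1 mol%), toluene, −60 °C; then NaOEt (0.3 equiv), EtOH, 0 °C → rt
Reagents that add atoms: none
Why: Intramolecular 1,5 C–H insertion of a donor/acceptor rhodium carbenoid into the benzylic, oxygen-activated C–H of the ortho aryloxymethyl ether, a known entry to cis-2-aryl-2,3-dihydrobenzofuran-3-carboxylates; the chiral carboxylate ligands choose one of the two enantiotopic benzylic hydrogens and so set C2 (S), and ethoxide then epimerises the acidic C3 to the more stable trans ester without touching C2.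

Step 10
Reactants: 16 ethyl (2S,3S)-7-(benzyloxy)-2-ArBn-5-bromo-2,3-dihydro-1-benzofuran-3-carboxylate
Product: 17 [(2S,3R)-7-(benzyloxy)-2-ArBn-5-bromo-2,3-dihydro-1-benzofuran-3-yl]methanol
Conditions: LiBH4, THF, 0 °C → rt
Reagents that add atoms: none
Why: Hydride reduction of the ester to the primary alcohol; LiBH4 leaves the aryl bromide and benzyl ethers alone, and C3 is no longer acidic afterwards (the descriptor changes from S to R by priority only).

Step 11
Reactants: 17 [(2S,3R)-7-(benzyloxy)-2-ArBn-5-bromo-2,3-dihydro-1-benzofuran-3-yl]methanol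
Product: 18 (2S,3R)-7-(benzyloxy)-2-ArBn-5-bromo-3-(TBSOCH2)-2,3-dihydro-1-benzofuran
Conditions: TBSCl, imidazole, DMF, rt
Reagents that add atoms: tert-butyldimethylsilyl chloride, CC(C)(C)[Si](C)(C)Cl
Why: Standard silylation of a primary alcohol; the silyl ether tolerates the organolithium, the enolate and nickel boride and is removed later by acid.

Step 12
Reactants: 18 (2S,3R)-7-(benzyloxy)-2-ArBn-5-bromo-3-(TBSOCH2)-2,3-dihydro-1-benzofuran
Product: 21 BF-CH2OH [(2S,3R)-7-(benzyloxy)-2-ArBn-3-(TBSOCH2)-2,3-dihydro-1-benzofuran-5-yl]methanol, via aryllithium 19 (not isolated), via aldehyde 20 (not isolated)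
Conditions: n-BuLi, THF, −78 °C; DMF, −78 → 0 °C; then MeOH, NaBH4, 0 °C
Reagents that add atoms: N,N-dimethylformamide, CN(C)C=O
Why: Bromine–lithium exchange at −78 °C outruns any deprotonation; Bouveault formylation of the aryllithium and borohydride reduction in the same flask turn the C5 bromide into the C7' hydroxymethyl group.

Step 13
Reactants: 21 BF-CH2OH
Product: 22 BF-CH2Br (2S,3R)-7-(benzyloxy)-2-ArBn-5-(bromomethyl)-3-(TBSOCH2)-2,3-dihydro-1-benzofuran
Conditions: CBr4, PPh3, CH2Cl2, 0 °C; used at once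
Reagents that add atoms: tetrabromomethane, BrC(Br)(Br)Br
Why: Appel reaction under neutral conditions, so the silyl ether and the acid-labile C2–O1 ether survive; the para-alkoxybenzylic bromide is labile and is not stored.

Step 14
Reactants: 6 2-[4-(benzyloxy)-3-methoxyphenyl]-1,3-dithiane; 4 (5S)-5-(MenO)furan-2(5H)-one; 22 BF-CH2Br
Product: 25 (3S,4S,5S)-3-(BF-CH2)-4-(2-ArBn-1,3-dithian-2-yl)-5-(MenO)oxolan-2-one, via 2-lithiodithiane 23 (not isolated), via lithium enolate 24 (not isolated)
Conditions: 6 (1.3 equiv), n-BuLi, THF, −30 °C; 4 (1.2 equiv), −78 °C; then 22 (1.0 equiv), DMPU, −78 → −20 °C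
Reagents that add atoms: none
Why: n-BuLi deprotonates 6 to the sulfur-stabilised benzylic anion 23, which adds 1,4 to C4 of 4 to give lithium enolate 24, and 24 is C-alkylated by the benzylic bromide 22 in an SN2 reaction; the closest known reaction type is the tandem conjugate addition–enolate benzylation of lithiated 2-aryl-1,3-dithianes on 5-alkoxyfuran-2(5H)-ones. Two bonds form (C4–C7 and C3–C7') and no ring closes. C4 (S) is controlled by the C5 acetal centre: the menthyloxy group shields its own face of the flat butenolide, so the anion enters anti to it. C3 (S) is controlled by C4: the enolate is alkylated on the face away from the bulky dithianyl group, which gives the 3,4-trans-4,5-trans lactone. The step needs 1,4 over 1,2 addition, which the soft and hindered dithiane anion secures, and C over O alkylation, which a lithium enolate with a reactive benzylic bromide secures. It also needs freedom from proton transfer, and 22 offers only silyl and benzyl ethers with no acidic C–H. Bromide 22 is the limiting component because it is the most valuable partner, and its remote stereocentres take no part in the face selection.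

Step 15
Reactants: 25 (3S,4S,5S)-3-(BF-CH2)-4-(2-ArBn-1,3-dithian-2-yl)-5-(MenO)oxolan-2-one
Product: 26 (3S,4S,5S)-3-(BF-CH2)-4-(ArBn-CH2)-5-(MenO)oxolan-2-one
Conditions: NiCl2·6H2O, NaBH4, MeOH/THF, 0 °C
Reagents that add atoms: none
Why: Nickel boride desulfurisation turns the dithioacetal carbon into the C7 methylene; no stereocentre is involved, and benzyl ethers, silyl ether and acyl acetal should survive.

Step 16
Reactants: 26 (3S,4S,5S)-3-(BF-CH2)-4-(ArBn-CH2)-5-(MenO)oxolan-2-one
Product: 30 (3S,4S)-3-{[(2S,3R)-7-(benzyloxy)-2-ArBn-3-(hydroxymethyl)-2,3-dihydro-1-benzofuran-5-yl]methyl}-4-(ArBn-CH2)oxolan-2-one, via aldehyde acid 27 (not isolated), via hydroxy acid 28 (not isolated), via silyl lactone 29 (not isolated)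
Conditions: NaBH4, KOH, THF/MeOH/H2O, 0 °C → rt; then 2 M HCl to pH 1, rt
Reagents that add atoms: potassium hydroxide, [K+].[OH-] (its oxygen enters the carboxyl group and can remain as the lactone carbonyl oxygen)
Why: Hydroxide opens the acyl acetal to a carboxylate and releases menthol and the C5 aldehyde, which borohydride reduces at once; acidification closes the γ-lactone and the aqueous acid then removes the primary silyl ether. C3 is α to a carboxylate during the basic stage and is not enolised, and C4 is protected by the fast reduction of the aldehyde.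

Step 17
Reactants: 30 tris-benzyl lactone alcohol
Product: 31 (3S,4S)-3-{[(2S,3R)-7-hydroxy-2-(4-hydroxy-3-methoxyphenyl)-3-(hydroxymethyl)-2,3-dihydro-1-benzofuran-5-yl]methyl}-4-(4-hydroxy-3-methoxybenzyl)oxolan-2-one (target)
Conditions: H2 (1 atm), 10% Pd/C, EtOAc/MeOH, rt, stopped at full conversion
Reagents that add atoms: none
Why: Hydrogenolysis of three aryl benzyl ethers, which cleave much faster than the cyclic benzylic C2–O1 bond under neutral conditions at 1 atm; no stereocentre is affected.

## Compound list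

1 | furfural (furan-2-carbaldehyde) | O=Cc1ccco1 | starting material
2 | 5-hydroxyfuran-2(5H)-one (racemic hemiacetal) | O=C1C=CC(O)O1 | intermediate
3 | (+)-menthol, (1S,2R,5S)-5-methyl-2-(propan-2-yl)cyclohexan-1-ol | CC(C)[C@H]1CC[C@H](C)C[C@@H]1O | starting material
4 | (5S)-5-{[(1S,2R,5S)-5-methyl-2-(propan-2-yl)cyclohexyl]oxy}furan-2(5H)-one | O=C1C=C[C@@H](O[C@H]2C[C@@H](C)CC[C@@H]2C(C)C)O1 | intermediate
5 | 4-(benzyloxy)-3-methoxybenzaldehyde (O-benzylvanillin) | COc1cc(C=O)ccc1OCc1ccccc1 | starting material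
6 | 2-[4-(benzyloxy)-3-methoxyphenyl]-1,3-dithiane | COc1cc(C2SCCCS2)ccc1OCc1ccccc1 | intermediate
7 | 2-(benzyloxy)phenol | Oc1ccccc1OCc1ccccc1 | starting material
8 | 2-(benzyloxy)-4-bromophenol | Oc1ccc(Br)cc1OCc1ccccc1 | intermediate
9 | 2-(benzyloxy)-4-bromo-6-iodophenol | Oc1c(I)cc(Br)cc1OCc1ccccc1 | intermediate
10 | [4-(benzyloxy)-3-methoxyphenyl]methanol | COc1cc(CO)ccc1OCc1ccccc1 | starting material
11 | 1-(benzyloxy)-4-(chloromethyl)-2-methoxybenzene | COc1cc(CCl)ccc1OCc1ccccc1 | intermediate
12 | 1-(benzyloxy)-2-{[4-(benzyloxy)-3-methoxyphenyl]methoxy}-5-bromo-3-iodobenzene | COc1cc(COc2c(I)cc(Br)cc2OCc2ccccc2)ccc1OCc1ccccc1 | intermediate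
13 | ethyl diazoacetate | CCOC(=O)C=[N+]=[N-] | starting material
14 | ethyl 2-[3-(benzyloxy)-2-{[4-(benzyloxy)-3-methoxyphenyl]methoxy}-5-bromophenyl]-2-diazoacetate | CCOC(=O)C(=[N+]=[N-])c1cc(Br)cc(OCc2ccccc2)c1OCc1ccc(OCc2ccccc2)c(OC)c1 | intermediate
15 | ethyl (2S,3R)-7-(benzyloxy)-2-[4-(benzyloxy)-3-methoxyphenyl]-5-bromo-2,3-dihydro-1-benzofuran-3-carboxylate (cis ester) | Brc1cc(OCc2ccccc2)c2c(c1)[C@@H](C(=O)OCC)[C@@H](c1ccc(OCc3ccccc3)c(OC)c1)O2 | intermediate
16 | ethyl (2S,3S)-7-(benzyloxy)-2-[4-(benzyloxy)-3-methoxyphenyl]-5-bromo-2,3-dihydro-1-benzofuran-3-carboxylate (trans ester) | Brc1cc(OCc2ccccc2)c2c(c1)[C@H](C(=O)OCC)[C@@H](c1ccc(OCc3ccccc3)c(OC)c1)O2 | intermediate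
17 | [(2S,3R)-7-(benzyloxy)-2-[4-(benzyloxy)-3-methoxyphenyl]-5-bromo-2,3-dihydro-1-benzofuran-3-yl]methanol | Brc1cc(OCc2ccccc2)c2c(c1)[C@H](CO)[C@@H](c1ccc(OCc3ccccc3)c(OC)c1)O2 | intermediate
18 | (2S,3R)-7-(benzyloxy)-2-[4-(benzyloxy)-3-methoxyphenyl]-5-bromo-3-({[tert-butyl(dimethyl)silyl]oxy}methyl)-2,3-dihydro-1-benzofuran | Brc1cc(OCc2ccccc2)c2c(c1)[C@H](CO[Si](C)(C)C(C)(C)C)[C@@H](c1ccc(OCc3ccccc3)c(OC)c1)O2 | intermediate
19 | 5-lithio derivative of 18, [(2S,3R)-7-(benzyloxy)-2-[4-(benzyloxy)-3-methoxyphenyl]-3-({[tert-butyl(dimethyl)silyl]oxy}methyl)-2,3-dihydro-1-benzofuran-5-yl]lithium | [Li]c1cc(OCc2ccccc2)c2c(c1)[C@H](CO[Si](C)(C)C(C)(C)C)[C@@H](c1ccc(OCc3ccccc3)c(OC)c1)O2 | intermediate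
20 | (2S,3R)-7-(benzyloxy)-2-[4-(benzyloxy)-3-methoxyphenyl]-3-({[tert-butyl(dimethyl)silyl]oxy}methyl)-2,3-dihydro-1-benzofuran-5-carbaldehyde | O=Cc1cc(OCc2ccccc2)c2c(c1)[C@H](CO[Si](C)(C)C(C)(C)C)[C@@H](c1ccc(OCc3ccccc3)c(OC)c1)O2 | intermediate
21 | [(2S,3R)-7-(benzyloxy)-2-[4-(benzyloxy)-3-methoxyphenyl]-3-({[tert-butyl(dimethyl)silyl]oxy}methyl)-2,3-dihydro-1-benzofuran-5-yl]methanol | OCc1cc(OCc2ccccc2)c2c(c1)[C@H](CO[Si](C)(C)C(C)(C)C)[C@@H](c1ccc(OCc3ccccc3)c(OC)c1)O2 | intermediate
22 | (2S,3R)-7-(benzyloxy)-2-[4-(benzyloxy)-3-methoxyphenyl]-5-(bromomethyl)-3-({[tert-butyl(dimethyl)silyl]oxy}methyl)-2,3-dihydro-1-benzofuran | BrCc1cc(OCc2ccccc2)c2c(c1)[C@H](CO[Si](C)(C)C(C)(C)C)[C@@H](c1ccc(OCc3ccccc3)c(OC)c1)O2 | intermediate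
23 | {2-[4-(benzyloxy)-3-methoxyphenyl]-1,3-dithian-2-yl}lithium | COc1cc(C2([Li])SCCCS2)ccc1OCc1ccccc1 | intermediate
24 | lithium enolate of (4S,5S)-4-{2-[4-(benzyloxy)-3-methoxyphenyl]-1,3-dithian-2-yl}-5-{[(1S,2R,5S)-5-methyl-2-(propan-2-yl)cyclohexyl]oxy}oxolan-2-one | COc1cc(C2(SCCCS2)[C@@H]2[C@@H](O[C@H]3C[C@@H](C)CC[C@@H]3C(C)C)OC(O[Li])=C2)ccc1OCc1ccccc1 | intermediate
25 | (3S,4S,5S)-3-{[(2S,3R)-7-(benzyloxy)-2-[4-(benzyloxy)-3-methoxyphenyl]-3-({[tert-butyl(dimethyl)silyl]oxy}methyl)-2,3-dihydro-1-benzofuran-5-yl]methyl}-4-{2-[4-(benzyloxy)-3-methoxyphenyl]-1,3-dithian-2-yl}-5-{[(1S,2R,5S)-5-methyl-2-(propan-2-yl)cyclohexyl]oxy}oxolan-2-one | COc1cc(C2(SCCCS2)[C@@H]2[C@@H](O[C@H]3C[C@@H](C)CC[C@@H]3C(C)C)OC(=O)[C@H]2Cc2cc(OCc3ccccc3)c3c(c2)[C@H](CO[Si](C)(C)C(C)(C)C)[C@@H](c2ccc(OCc4ccccc4)c(OC)c2)O3)ccc1OCc1ccccc1 | intermediate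
26 | (3S,4S,5S)-3-{[(2S,3R)-7-(benzyloxy)-2-[4-(benzyloxy)-3-methoxyphenyl]-3-({[tert-butyl(dimethyl)silyl]oxy}methyl)-2,3-dihydro-1-benzofuran-5-yl]methyl}-4-[4-(benzyloxy)-3-methoxybenzyl]-5-{[(1S,2R,5S)-5-methyl-2-(propan-2-yl)cyclohexyl]oxy}oxolan-2-one | COc1cc(C[C@@H]2[C@@H](O[C@H]3C[C@@H](C)CC[C@@H]3C(C)C)OC(=O)[C@H]2Cc2cc(OCc3ccccc3)c3c(c2)[C@H](CO[Si](C)(C)C(C)(C)C)[C@@H](c2ccc(OCc4ccccc4)c(OC)c2)O3)ccc1OCc1ccccc1 | intermediate
27 | (2S,3S)-2-{[(2S,3R)-7-(benzyloxy)-2-[4-(benzyloxy)-3-methoxyphenyl]-3-({[tert-butyl(dimethyl)silyl]oxy}methyl)-2,3-dihydro-1-benzofuran-5-yl]methyl}-3-[4-(benzyloxy)-3-methoxybenzyl]-4-oxobutanoic acid (aldehyde acid, present as carboxylate) | COc1cc(C[C@H](C=O)[C@H](Cc2cc(OCc3ccccc3)c3c(c2)[C@H](CO[Si](C)(C)C(C)(C)C)[C@@H](c2ccc(OCc4ccccc4)c(OC)c2)O3)C(=O)O)ccc1OCc1ccccc1 | intermediate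
28 | (2S,3S)-2-{[(2S,3R)-7-(benzyloxy)-2-[4-(benzyloxy)-3-methoxyphenyl]-3-({[tert-butyl(dimethyl)silyl]oxy}methyl)-2,3-dihydro-1-benzofuran-5-yl]methyl}-3-[4-(benzyloxy)-3-methoxybenzyl]-4-hydroxybutanoic acid (hydroxy acid) | COc1cc(C[C@H](CO)[C@H](Cc2cc(OCc3ccccc3)c3c(c2)[C@H](CO[Si](C)(C)C(C)(C)C)[C@@H](c2ccc(OCc4ccccc4)c(OC)c2)O3)C(=O)O)ccc1OCc1ccccc1 | intermediate
29 | (3S,4S)-3-{[(2S,3R)-7-(benzyloxy)-2-[4-(benzyloxy)-3-methoxyphenyl]-3-({[tert-butyl(dimethyl)silyl]oxy}methyl)-2,3-dihydro-1-benzofuran-5-yl]methyl}-4-[4-(benzyloxy)-3-methoxybenzyl]oxolan-2-one (silyl lactone) | COc1cc(C[C@@H]2COC(=O)[C@H]2Cc2cc(OCc3ccccc3)c3c(c2)[C@H](CO[Si](C)(C)C(C)(C)C)[C@@H](c2ccc(OCc4ccccc4)c(OC)c2)O3)ccc1OCc1ccccc1 | intermediate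
30 | (3S,4S)-3-{[(2S,3R)-7-(benzyloxy)-2-[4-(benzyloxy)-3-methoxyphenyl]-3-(hydroxymethyl)-2,3-dihydro-1-benzofuran-5-yl]methyl}-4-[4-(benzyloxy)-3-methoxybenzyl]oxolan-2-one | COc1cc(C[C@@H]2COC(=O)[C@H]2Cc2cc(OCc3ccccc3)c3c(c2)[C@H](CO)[C@@H](c2ccc(OCc4ccccc4)c(OC)c2)O3)ccc1OCc1ccccc1 | intermediate
31 | (3S,4S)-3-{[(2S,3R)-7-hydroxy-2-(4-hydroxy-3-methoxyphenyl)-3-(hydroxymethyl)-2,3-dihydro-1-benzofuran-5-yl]methyl}-4-(4-hydroxy-3-methoxybenzyl)oxolan-2-one | COc1cc(C[C@@H]2COC(=O)[C@H]2Cc2cc(O)c3c(c2)[C@H](CO)[C@@H](c2ccc(O)c(OC)c2)O3)ccc1O | target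

## Step count and least certain steps

Total: 17 steps. Longest linear sequence: 13 steps (7 → 8 → 9 → 12 → 14 → 16 → 17 → 18 → 21 → 22 → 25 → 26 → 30 → 31).

**Step 14 (key step).** The conjugate addition should be dependable. The likely failure is the second stage: alkylation of enolate 24, which sits beside a quaternary dithiane carbon, may be slower than proton quench or decay of the labile para-alkoxybenzylic bromide, so the valuable electrophile is used up unproductively. Incomplete face selection at C3 is a lesser risk. Fallback (sets out from 6 and 4, returns at 26): the two bond formations are separated. Anion 23 is added to 4 as before, but the enolate is protonated (NH4Cl) to give the 1,4-adduct (4S,5S)-4-{2-[4-(benzyloxy)-3-methoxyphenyl]-1,3-dithian-2-yl}-5-(MenO)oxolan-2-one F1. Nickel boride (NiCl2·6H2O, NaBH4) removes the dithiane to give the 4-benzyl lactone (4S,5S)-4-[4-(benzyloxy)-3-methoxybenzyl]-5-(MenO)oxolan-2-one F2. Its less hindered enolate (LDA, THF, −78 °C), which can be used in excess, is alkylated with 22 in the presence of DMPU, anti to the C4 benzyl group, to give 26 directly.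

**Step 8.** Coupling at an iodide next to a bulky ortho ether may be slow, and palladium can decompose the diazo compounds with loss of nitrogen, which would erode 14. Fallback (sets out from 12, returns at 14): Negishi coupling of 12 with the Reformatsky reagent BrZnCH2CO2Et (Pd2(dba)3, XPhos, THF, rt), selective for C–I, gives ethyl 2-[3-(benzyloxy)-2-{[4-(benzyloxy)-3-methoxyphenyl]methoxy}-5-bromophenyl]acetate F3. Regitz diazo transfer (4-acetamidobenzenesulfonyl azide, DBU, MeCN) then gives 14.

**Step 9.** The extra ortho benzyloxy group may change the conformation of the reacting ether and lower the enantio-discrimination of the catalyst. Reversible E1cB opening of the dihydrofuran during the ethoxide epimerisation could also erode the configuration at C2. Fallback (sets out from 14, returns at 17): insertion with achiral Rh2(OAc)4, dirhodium tetraacetate, followed by NaOEt gives the racemic trans ethyl ester F4. LiOH gives the racemic trans acid F5. Classical resolution by crystallisation of its salt with one enantiomer of 1-phenylethylamine gives (2S,3S)-7-(benzyloxy)-2-[4-(benzyloxy)-3-methoxyphenyl]-5-bromo-2,3-dihydro-1-benzofuran-3-carboxylic acid F6. BH3·THF reduces F6 to 17.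

**Step 16.** Hydroxide may enolise aldehyde acid 27 before hydride reaches it, which would epimerise C4 and lead to a cis lactone. Fallback (sets out from 26, returns at 30): the acetal is unmasked under acid. Aqueous HCl in dioxane hydrolyses the menthyl acetal, and the silyl ether with it, to the lactol (3S,4S)-3-{[(2S,3R)-7-(benzyloxy)-2-[4-(benzyloxy)-3-methoxyphenyl]-3-(hydroxymethyl)-2,3-dihydro-1-benzofuran-5-yl]methyl}-4-[4-(benzyloxy)-3-methoxybenzyl]-5-hydroxyoxolan-2-one F7. NaBH4 in hydrogencarbonate-buffered aqueous ethanol reduces its open aldehyde form, and acidification closes the lactone to 30. This route trades the base risk for exposure of the C2–O1 ether to warm acid.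

**Step 17.** Over-reduction is possible: once the phenols are free, the benzylic C2–O1 bond of the dihydrofuran may undergo hydrogenolytic ring opening. Fallback (sets out from 30, returns at 31): non-reductive debenzylation with BCl3 and pentamethylbenzene as cation scavenger in CH2Cl2 at −78 °C; no new compound arises (F0).

## Further compounds

F1 | step 14 | (4S,5S)-4-{2-[4-(benzyloxy)-3-methoxyphenyl]-1,3-dithian-2-yl}-5-{[(1S,2R,5S)-5-methyl-2-(propan-2-yl)cyclohexyl]oxy}oxolan-2-one | COc1cc(C2(SCCCS2)[C@@H]2[C@@H](O[C@H]3C[C@@H](C)CC[C@@H]3C(C)C)OC(=O)C2)ccc1OCc1ccccc1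
F2 | step 14 | (4S,5S)-4-[4-(benzyloxy)-3-methoxybenzyl]-5-{[(1S,2R,5S)-5-methyl-2-(propan-2-yl)cyclohexyl]oxy}oxolan-2-one | COc1cc(C[C@@H]2[C@@H](O[C@H]3C[C@@H](C)CC[C@@H]3C(C)C)OC(=O)C2)ccc1OCc1ccccc1
F3 | step 8 | ethyl 2-[3-(benzyloxy)-2-{[4-(benzyloxy)-3-methoxyphenyl]methoxy}-5-bromophenyl]acetate | CCOC(=O)Cc1cc(Br)cc(OCc2ccccc2)c1OCc1ccc(OCc2ccccc2)c(OC)c1
F4 | step 9 | racemic trans ethyl 7-(benzyloxy)-2-[4-(benzyloxy)-3-methoxyphenyl]-5-bromo-2,3-dihydro-1-benzofuran-3-carboxylate, (2S,3S) and (2R,3R) | Brc1cc(OCc2ccccc2)c2c(c1)[C@H](C(=O)OCC)[C@@H](c1ccc(OCc3ccccc3)c(OC)c1)O2.Brc1cc(OCc2ccccc2)c2c(c1)[C@@H](C(=O)OCC)[C@H](c1ccc(OCc3ccccc3)c(OC)c1)O2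
F5 | step 9 | racemic trans 7-(benzyloxy)-2-[4-(benzyloxy)-3-methoxyphenyl]-5-bromo-2,3-dihydro-1-benzofuran-3-carboxylic acid, (2S,3S) and (2R,3R) | Brc1cc(OCc2ccccc2)c2c(c1)[C@H](C(=O)O)[C@@H](c1ccc(OCc3ccccc3)c(OC)c1)O2.Brc1cc(OCc2ccccc2)c2c(c1)[C@@H](C(=O)O)[C@H](c1ccc(OCc3ccccc3)c(OC)c1)O2
F6 | step 9 | (2S,3S)-7-(benzyloxy)-2-[4-(benzyloxy)-3-methoxyphenyl]-5-bromo-2,3-dihydro-1-benzofuran-3-carboxylic acid | Brc1cc(OCc2ccccc2)c2c(c1)[C@H](C(=O)O)[C@@H](c1ccc(OCc3ccccc3)c(OC)c1)O2
F7 | step 16 | (3S,4S)-3-{[(2S,3R)-7-(benzyloxy)-2-[4-(benzyloxy)-3-methoxyphenyl]-3-(hydroxymethyl)-2,3-dihydro-1-benzofuran-5-yl]methyl}-4-[4-(benzyloxy)-3-methoxybenzyl]-5-hydroxyoxolan-2-one (C5 anomers) | COc1cc(C[C@@H]2C(O)OC(=O)[C@H]2Cc2cc(OCc3ccccc3)c3c(c2)[C@H](CO)[C@@H](c2ccc(OCc4ccccc4)c(OC)c2)O3)ccc1OCc1ccccc1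
F0 | step 17 | none | none
A1 | alternative 1 | methyl (2S,3S)-7-(benzyloxy)-2-[4-(benzyloxy)-3-methoxyphenyl]-5-bromo-2,3-dihydro-1-benzofuran-3-carboxylate | Brc1cc(OCc2ccccc2)c2c(c1)[C@H](C(=O)OC)[C@@H](c1ccc(OCc3ccccc3)c(OC)c1)O2
A2 | alternative 1 | methyl 2-[3-(benzyloxy)-2-{[4-(benzyloxy)-3-methoxyphenyl]methoxy}-5-bromophenyl]-2-diazoacetate | COC(=O)C(=[N+]=[N-])c1cc(Br)cc(OCc2ccccc2)c1OCc1ccc(OCc2ccccc2)c(OC)c1
A3 | alternative 2 | (3S,4S)-3-{[(2S,3R)-7-(benzyloxy)-2-[4-(benzyloxy)-3-methoxyphenyl]-3-{[(2,2,6,6-tetramethylpiperidin-1-yl)oxy]methyl}-2,3-dihydro-1-benzofuran-5-yl]methyl}-4-[4-(benzyloxy)-3-methoxybenzyl]oxolan-2-one | COc1cc(C[C@@H]2COC(=O)[C@H]2Cc2cc(OCc3ccccc3)c3c(c2)[C@H](CON2C(C)(C)CCCC2(C)C)[C@@H](c2ccc(OCc4ccccc4)c(OC)c2)O3)ccc1OCc1ccccc1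
A4 | alternative 2 | (3S,4S)-3-[3-(benzyloxy)-4-{[(1S)-1-[4-(benzyloxy)-3-methoxyphenyl]prop-2-en-1-yl]oxy}-5-bromobenzyl]-4-[4-(benzyloxy)-3-methoxybenzyl]oxolan-2-one | COc1cc(C[C@@H]2COC(=O)[C@H]2Cc2cc(Br)c(O[C@@H](C=C)c3ccc(OCc4ccccc4)c(OC)c3)c(OCc3ccccc3)c2)ccc1OCc1ccccc1
A5 | alternative 3 | (3S,4S)-3-{[(2S,3R)-7-(benzyloxy)-2-[4-(benzyloxy)-3-methoxyphenyl]-3-({[tert-butyl(dimethyl)silyl]oxy}methyl)-2,3-dihydro-1-benzofuran-5-yl]methyl}-4-[4-(benzyloxy)-3-methoxybenzyl]oxolan-2-one | COc1cc(C[C@@H]2COC(=O)[C@H]2Cc2cc(OCc3ccccc3)c3c(c2)[C@H](CO[Si](C)(C)C(C)(C)C)[C@@H](c2ccc(OCc4ccccc4)c(OC)c2)O3)ccc1OCc1ccccc1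
A6 | alternative 3 | (3S,4S)-3-[3-(benzyloxy)-5-(2-{[tert-butyl(dimethyl)silyl]oxy}-1-[(4-methylphenyl)sulfonyl]ethyl)-4-hydroxybenzyl]-4-[4-(benzyloxy)-3-methoxybenzyl]oxolan-2-one (sulfone carbon as a mixture of epimers) | COc1cc(C[C@@H]2COC(=O)[C@H]2Cc2cc(OCc3ccccc3)c(O)c(C(CO[Si](C)(C)C(C)(C)C)S(=O)(=O)c3ccc(C)cc3)c2)ccc1OCc1ccccc1
A7 | alternative 3 | ortho-quinone methide, (3S,4S)-3-{[5-(benzyloxy)-3-(2-{[tert-butyl(dimethyl)silyl]oxy}ethylidene)-4-oxocyclohexa-1,5-dien-1-yl]methyl}-4-[4-(benzyloxy)-3-methoxybenzyl]oxolan-2-one | COc1cc(C[C@@H]2COC(=O)[C@H]2CC2=CC(=CCO[Si](C)(C)C(C)(C)C)C(=O)C(OCc3ccccc3)=C2)ccc1OCc1ccccc1
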